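The target is cut at the aryl ketone bond between coumarin C8 and the ketone carbon. The acyl half is a γ-hydroxy enone: its ketone carbon and its carbinol carbon are 1,4-related through cyclohexene C1 and C6, so it is carried as the bicyclic enoate γ-lactone 18. The key step generates the C8 aryllithium of bromocoumarin 10 beside its own 7-phenoxide, which switches off the pyranone carbonyl, and lets it open lactone 18: one operation forms the C8–C(=O) bond and releases the (S)-alcohol, with no protecting group on either half. Lactone 18 comes from a Diels–Alder reaction of (S)-5-methylfuran-2(5H)-one; bromide 10 from phloroglucinol by Pechmann condensation and a regiodefining Claisen rearrangement.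

Key step: step 12

Remark: the target is taken to rest as the open γ-hydroxy enone drawn (conjugated and hydrogen-bonded to O7–H), not as its cyclic lactol; the last step is therefore worked up cold and weakly acidic.

**Aryl half**

Step 1
Reactants: 1 phloroglucinol; 2 ethyl 2-methyl-3-oxobutanoate
Product: 3 5,7-dihydroxy-3,4-dimethyl-2H-chromen-2-one
Conditions: conc. H2SO4, 0 °C → rt
Reagents that add atoms: none
Why: Pechmann condensation; the threefold symmetry of 1 leaves a single regiochemical outcome.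

Step 2
Reactants: 3 5,7-dihydroxy-3,4-dimethyl-2H-chromen-2-one
Product: 4 5-hydroxy-3,4-dimethyl-2-oxo-2H-chromen-7-yl 2,2-dimethylpropanoate
Conditions: PivCl (1.05 equiv), Et3N (1.2 equiv), THF, −20 → 0 °C
Reagents that add atoms: pivaloyl chloride, CC(C)(C)C(Cl)=O
Why: Kinetically controlled O-acylation; the 7-OH is conjugated to the pyranone carbonyl (more acidic) and unhindered, the 5-OH is peri to the C4 methyl, so one equivalent of a bulky acyl chloride should acylate O7.

Step 3
Reactants: 4 5-hydroxy-3,4-dimethyl-2-oxo-2H-chromen-7-yl 2,2-dimethylpropanoate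
Product: 5 3,4-dimethyl-2-oxo-5-(prop-2-en-1-yloxy)-2H-chromen-7-yl 2,2-dimethylpropanoate
Conditions: allyl bromide (1.5 equiv), K2CO3, acetone, 55 °C
Reagents that add atoms: allyl bromide, C=CCBr
Why: Williamson etherification of the remaining phenol; an aryl pivalate should survive K2CO3 in dry acetone.

Step 4
Reactants: 5 3,4-dimethyl-2-oxo-5-(prop-2-en-1-yloxy)-2H-chromen-7-yl 2,2-dimethylpropanoate
Product: 6 5-hydroxy-3,4-dimethyl-2-oxo-6-(prop-2-en-1-yl)-2H-chromen-7-yl 2,2-dimethylpropanoate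
Conditions: PhNEt2, 190 °C
Reagents that add atoms: none
Why: Aromatic Claisen rearrangement; from O5 the allyl group can reach only C6, because the other ortho carbon is the ring-fusion atom C4a, so the C6 carbon substituent is placed without ambiguity.

Step 5
Reactants: 6 5-hydroxy-3,4-dimethyl-2-oxo-6-(prop-2-en-1-yl)-2H-chromen-7-yl 2,2-dimethylpropanoate
Product: 8 7-hydroxy-5-methoxy-3,4-dimethyl-6-(prop-2-en-1-yl)-2H-chromen-2-one, via methoxy pivalate 7 (not isolated)
Conditions: MeI (3 equiv), K2CO3, acetone, 50 °C; evaporate volatiles; K2CO3, MeOH, rt; acidic work-up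
Reagents that add atoms: iodomethane, CI
Why: Williamson methylation of the hindered 5-OH, then transesterification of the activated aryl pivalate with methanol in the same flask (after excess MeI is removed) to free O7.

Step 6
Reactants: 8 7-hydroxy-5-methoxy-3,4-dimethyl-6-(prop-2-en-1-yl)-2H-chromen-2-one
Product: 9 8-bromo-7-hydroxy-5-methoxy-3,4-dimethyl-6-(prop-2-en-1-yl)-2H-chromen-2-one
Conditions: NBS (1.0 equiv), MeCN, −20 °C, dark
Reagents that add atoms: N-bromosuccinimide, O=C1CCC(=O)N1Br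
Why: Electrophilic aromatic bromination; C8 is the only unsubstituted ring carbon and is activated by 7-OH (ortho), O1 (ortho) and 5-OMe (para), so ring bromination should outrun attack on the monosubstituted allyl alkene at low temperature.

Step 7
Reactants: 9 8-bromo-7-hydroxy-5-methoxy-3,4-dimethyl-6-(prop-2-en-1-yl)-2H-chromen-2-one
Product: 10 8-bromo-7-hydroxy-5-methoxy-3,4-dimethyl-6-(3-methylbut-2-en-1-yl)-2H-chromen-2-one
Conditions: 2-methylbut-2-ene (large excess), 2nd-generation Ru–NHC benzylidene metathesis catalyst (5 mol%), CH2Cl2, 40 °C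
Reagents that add atoms: 2-methylbut-2-ene, CC=C(C)C
Why: Olefin cross-metathesis converts the terminal allyl group into prenyl; free phenols and aryl bromides are tolerated by this catalyst class.

**Acyl half**

Step 8
Reactants: 11 (2E)-pent-2-enal
Product: 12 (1E,3E)-trimethyl(penta-1,3-dien-1-yloxy)silane
Conditions: TMSCl, Et3N, ZnCl2 (cat.), Et2O, reflux; distillation
Reagents that add atoms: chlorotrimethylsilane, C[Si](C)(C)Cl
Why: Soft enolization (O-silylation, then γ-deprotonation) should give the silyl dienol ether mainly as the (1E,3E)-isomer; any (3Z)-isomer cannot reach the s-cis conformation and is inert in step 9.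

Step 9
Reactants: 13 (5S)-5-methylfuran-2(5H)-one; 12 (1E,3E)-trimethyl(penta-1,3-dien-1-yloxy)silane
Product: 15 (3S,3aR,4R,7S,7aR)-7-hydroxy-3,4-dimethyl-3a,4,7,7a-tetrahydro-2-benzofuran-1(3H)-one, via silyl ether adduct 14 (not isolated)
Conditions: 12 (3 equiv), BHT (cat.), toluene, 140 °C, sealed tube; then 1 M HCl, THF, 0 °C
Reagents that add atoms: none
Why: Diels–Alder cycloaddition; the 1-silyloxy group enforces "ortho" regiochemistry (its carbon bonds to the lactone α-carbon, the methyl-bearing terminus to the β-carbon), the diene adds to the face of 13 anti to the C5 methyl (sets C3a), the endo transition state places the outward methyl of the E,E-diene cis to the lactone ring (sets C4), and the acidic work-up cleaves the TMS ether.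

Step 10
Reactants: 15 (3S,3aR,4R,7S,7aR)-7-hydroxy-3,4-dimethyl-3a,4,7,7a-tetrahydro-2-benzofuran-1(3H)-one
Product: 16 (3S,3aR,4R,7S,7aR)-7-hydroxy-3,4-dimethylhexahydro-2-benzofuran-1(3H)-one
Conditions: H2 (1 atm), 10% Pd/C, EtOAc, rt
Reagents that add atoms: none
Why: Catalytic hydrogenation of the isolated cis-disubstituted ring alkene; no stereocenter is formed or touched.

Step 11
Reactants: 16 (3S,3aR,4R,7S,7aR)-7-hydroxy-3,4-dimethylhexahydro-2-benzofuran-1(3H)-one
Product: 18 (3S,3aR,4R)-3,4-dimethyl-3a,4,5,6-tetrahydro-2-benzofuran-1(3H)-one, via mesylate 17 (not isolated)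
Conditions: MsCl, Et3N, CH2Cl2, 0 °C; then DBU, 0 °C → rt
Reagents that add atoms: none
Why: Mesylation and E1cB elimination (C7a–H is α to the lactone carbonyl) should give the conjugated enoate; C7 and C7a lose their configuration by design, while C3a in 18 is not conjugated to the carbonyl through an enolizable position and C3 and C4 are remote, so these three centers are kept.

**Fragment union**

Step 12
Reactants: 10 8-bromo-7-hydroxy-5-methoxy-3,4-dimethyl-6-(3-methylbut-2-en-1-yl)-2H-chromen-2-one; 18 (3S,3aR,4R)-3,4-dimethyl-3a,4,5,6-tetrahydro-2-benzofuran-1(3H)-one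
Product: 22 7-hydroxy-8-{(5R,6R)-6-[(1S)-1-hydroxyethyl]-5-methylcyclohex-1-ene-1-carbonyl}-5-methoxy-3,4-dimethyl-6-(3-methylbut-2-en-1-yl)-2H-chromen-2-one, via sodium phenoxide 19 (not isolated), via aryllithium 20 (not isolated), via lithium lactolate 21 (not isolated)
Conditions: NaH (1.05 equiv), THF, 0 °C; t-BuLi (2.05 equiv), −78 °C; 18 (1.3 equiv), −78 → −40 °C; AcOH (3 equiv), −78 °C
Reagents that add atoms: none
Why: NaH gives the 7-phenoxide, whose charge is delocalized through C4a and C4=C3 into the pyranone carbonyl (a vinylogous carboxylate), so coumarin C2 is switched off as an electrophile; Br/Li exchange with t-BuLi, faster than carbonyl addition at −78 °C, then gives the C8 aryllithium, which cannot reach its own ring-held C2. The aryllithium adds to the carbonyl of the α-alkylidene γ-lactone 18, and the tetrahedral lactolate 21 keeps the ketone masked until the quench, so no second addition should occur. The closest known reaction is the ring-opening acylation of lactones by o-lithiophenoxides made from o-bromophenols, which gives hydroxy ketones. No ring is closed and no stereocenter is formed: the lactone ring is opened, and C4, C3a and C3 of 18 become C5, C6 and C1′ of the side chain unchanged. The step needs chemoselectivity for the lactone of 18 over the coumarin lactone (secured by the phenoxide) and 1,2- over 1,4-addition (hard aryllithium, β-substituted enoate). On protonation the lactol should open to the hydroxy ketone, which gains conjugation and the O7–H···O=C hydrogen bond.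

**Compound list**

1 | phloroglucinol | Oc1cc(O)cc(O)c1 | starting material
2 | ethyl 2-methyl-3-oxobutanoate | CCOC(=O)C(C)C(C)=O | starting material
3 | 5,7-dihydroxy-3,4-dimethyl-2H-chromen-2-one | Oc1cc(O)cc2oc(=O)c(C)c(C)c12 | intermediate
4 | 5-hydroxy-3,4-dimethyl-2-oxo-2H-chromen-7-yl 2,2-dimethylpropanoate | Oc1cc(OC(=O)C(C)(C)C)cc2oc(=O)c(C)c(C)c12 | intermediate
5 | 3,4-dimethyl-2-oxo-5-(prop-2-en-1-yloxy)-2H-chromen-7-yl 2,2-dimethylpropanoate | C=CCOc1cc(OC(=O)C(C)(C)C)cc2oc(=O)c(C)c(C)c12 | intermediate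
6 | 5-hydroxy-3,4-dimethyl-2-oxo-6-(prop-2-en-1-yl)-2H-chromen-7-yl 2,2-dimethylpropanoate | Oc1c(CC=C)c(OC(=O)C(C)(C)C)cc2oc(=O)c(C)c(C)c12 | intermediate
7 | 5-methoxy-3,4-dimethyl-2-oxo-6-(prop-2-en-1-yl)-2H-chromen-7-yl 2,2-dimethylpropanoate | COc1c(CC=C)c(OC(=O)C(C)(C)C)cc2oc(=O)c(C)c(C)c12 | intermediate
8 | 7-hydroxy-5-methoxy-3,4-dimethyl-6-(prop-2-en-1-yl)-2H-chromen-2-one | COc1c(CC=C)c(O)cc2oc(=O)c(C)c(C)c12 | intermediate
9 | 8-bromo-7-hydroxy-5-methoxy-3,4-dimethyl-6-(prop-2-en-1-yl)-2H-chromen-2-one | COc1c(CC=C)c(O)c(Br)c2oc(=O)c(C)c(C)c12 | intermediate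
10 | 8-bromo-7-hydroxy-5-methoxy-3,4-dimethyl-6-(3-methylbut-2-en-1-yl)-2H-chromen-2-one | COc1c(CC=C(C)C)c(O)c(Br)c2oc(=O)c(C)c(C)c12 | intermediate
11 | (2E)-pent-2-enal | CC/C=C/C=O | starting material
12 | (1E,3E)-trimethyl(penta-1,3-dien-1-yloxy)silane | C/C=C/C=C/O[Si](C)(C)C | intermediate
13 | (5S)-5-methylfuran-2(5H)-one | C[C@@H]1OC(=O)C=C1 | starting material
14 | (3S,3aR,4R,7S,7aR)-3,4-dimethyl-7-(trimethylsilyloxy)-3a,4,7,7a-tetrahydro-2-benzofuran-1(3H)-one | O=C1[C@H]2[C@@H](O[Si](C)(C)C)C=C[C@@H](C)[C@H]2[C@H](C)O1 | intermediate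
15 | (3S,3aR,4R,7S,7aR)-7-hydroxy-3,4-dimethyl-3a,4,7,7a-tetrahydro-2-benzofuran-1(3H)-one | O=C1[C@H]2[C@@H](O)C=C[C@@H](C)[C@H]2[C@H](C)O1 | intermediate
16 | (3S,3aR,4R,7S,7aR)-7-hydroxy-3,4-dimethylhexahydro-2-benzofuran-1(3H)-one | O=C1[C@H]2[C@@H](O)CC[C@@H](C)[C@H]2[C@H](C)O1 | intermediate
17 | (3S,3aR,4R,7S,7aR)-3,4-dimethyl-1-oxooctahydro-2-benzofuran-7-yl methanesulfonate | O=C1[C@H]2[C@@H](OS(C)(=O)=O)CC[C@@H](C)[C@H]2[C@H](C)O1 | intermediate
18 | (3S,3aR,4R)-3,4-dimethyl-3a,4,5,6-tetrahydro-2-benzofuran-1(3H)-one | O=C1C2=CCC[C@@H](C)[C@H]2[C@H](C)O1 | intermediate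
19 | sodium 8-bromo-5-methoxy-3,4-dimethyl-6-(3-methylbut-2-en-1-yl)-2-oxo-2H-chromen-7-olate | COc1c(CC=C(C)C)c([O-])c(Br)c2oc(=O)c(C)c(C)c12.[Na+] | intermediate
20 | sodium 8-lithio-5-methoxy-3,4-dimethyl-6-(3-methylbut-2-en-1-yl)-2-oxo-2H-chromen-7-olate | COc1c(CC=C(C)C)c([O-])c([Li])c2oc(=O)c(C)c(C)c12.[Na+] | intermediate
21 | lithium sodium salt of the lactol adduct (C8 aryl on the former lactone carbonyl carbon; lactol carbon unassigned) | [Li+].[Na+].[O-]C1(c2c([O-])c(CC=C(C)C)c(OC)c3c(C)c(C)c(=O)oc23)C2=CCC[C@@H](C)[C@H]2[C@H](C)O1 | intermediate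
22 | 7-hydroxy-8-{(5R,6R)-6-[(1S)-1-hydroxyethyl]-5-methylcyclohex-1-ene-1-carbonyl}-5-methoxy-3,4-dimethyl-6-(3-methylbut-2-en-1-yl)-2H-chromen-2-one | COc1c(CC=C(C)C)c(O)c(C(=O)C2=CCC[C@@H](C)[C@H]2[C@H](C)O)c2oc(=O)c(C)c(C)c12 | target

**Step count and risks**

Total steps: 12. Longest linear sequence: 8 (steps 1–7 and 12).

Steps most likely to fail:

1. Step 12. What may go wrong: proton transfer from the γ-CH2 of enoate lactone 18 to the aryllithium, or a bimolecular addition too slow to compete with attack of t-BuLi or of the aryllithium on a pyranone carbonyl. Fallback (the acyl transfer is made intramolecular; it sets out from 18 and 10 and returns at 22): saponification of 18 (LiOH, THF–H2O) should give lithium (5R,6R)-6-[(1S)-1-hydroxyethyl]-5-methylcyclohex-1-ene-1-carboxylate F1. Silylation of both oxygens (TBSCl, imidazole, DMF) should give the silyl ester silyl ether F2, and K2CO3 in MeOH–H2O should cleave only the silyl ester to give the O-TBS acid F3. Steglich esterification of F3 with phenol 10 (EDC·HCl, DMAP, CH2Cl2) should give the aryl ester F4. t-BuLi (2 equiv, THF, −100 °C) should then trigger Br/Li exchange and an immediate 1,3 O→C acyl shift (anionic Fries rearrangement) to the 8-acyl phenol silyl ether F5, and HF·pyridine should remove the silyl group to give 22.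

2. Step 9. What may go wrong: low dienophile reactivity of the butenolide at temperatures the silyl dienol ether survives, incomplete endo selectivity (which erodes the C4 configuration), and geometric impurity of the diene. Fallback (a geometry-pure, more reactive nitrogen diene; it sets out from 13 and returns at 18): sorbic acid is converted with DPPA and Et3N into (2E,4E)-hexa-2,4-dienoyl azide F6. Curtius rearrangement (toluene, 80 °C) should give (1E,3E)-1-isocyanatopenta-1,3-diene F7, trapped with t-BuOH as tert-butyl (1E,3E)-penta-1,3-dien-1-ylcarbamate F8. Diels–Alder reaction of F8 with 13 (toluene, 90 °C) should give the endo, anti adduct tert-butyl [(3S,3aR,4R,7S,7aR)-3,4-dimethyl-1-oxo-1,3,3a,4,7,7a-hexahydro-2-benzofuran-7-yl]carbamate F9, and hydrogenation (H2, Pd/C) its saturated analogue F10. t-BuOK (THF, 0 °C) should expel the carbamate by E1cB elimination to give 18.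

3. Step 6. What may go wrong: bromonium formation at the allyl group with capture by the neighbouring 7-OH (bromoetherification), or over-bromination. Fallback (bromine is introduced before any alkene and then serves as the blocking group for a Claisen rearrangement; it sets out from 4 and returns at 10): methylation of 4 (MeI, K2CO3, acetone) should give 5-methoxy-3,4-dimethyl-2-oxo-2H-chromen-7-yl 2,2-dimethylpropanoate F11, and methanolysis (K2CO3, MeOH) 7-hydroxy-5-methoxy-3,4-dimethyl-2H-chromen-2-one F12. NBS should brominate C8, the position favoured in 7-hydroxycoumarins (ortho to OH, para to OMe, less hindered than C6), to give 8-bromo-7-hydroxy-5-methoxy-3,4-dimethyl-2H-chromen-2-one F13. Pd(PPh3)4-catalysed O-alkylation with tert-butyl 2-methylbut-3-en-2-yl carbonate F14 (made from 2-methylbut-3-en-2-ol, n-BuLi and Boc2O) should give 8-bromo-5-methoxy-3,4-dimethyl-7-[(2-methylbut-3-en-2-yl)oxy]-2H-chromen-2-one F15. Its aromatic Claisen rearrangement (toluene, 110 °C) has C6 as the only open ortho position and should give 10.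

Further compounds
F1 | step 12 | lithium (5R,6R)-6-[(1S)-1-hydroxyethyl]-5-methylcyclohex-1-ene-1-carboxylate | [Li+].[O-]C(=O)C1=CCC[C@@H](C)[C@H]1[C@H](C)O
F2 | step 12 | tert-butyldimethylsilyl (5R,6R)-6-[(1S)-1-(tert-butyldimethylsilyloxy)ethyl]-5-methylcyclohex-1-ene-1-carboxylate | CC(C)(C)[Si](C)(C)OC(=O)C1=CCC[C@@H](C)[C@H]1[C@H](C)O[Si](C)(C)C(C)(C)C
F3 | step 12 | (5R,6R)-6-[(1S)-1-(tert-butyldimethylsilyloxy)ethyl]-5-methylcyclohex-1-ene-1-carboxylic acid | OC(=O)C1=CCC[C@@H](C)[C@H]1[C@H](C)O[Si](C)(C)C(C)(C)C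
F4 | step 12 | 8-bromo-5-methoxy-3,4-dimethyl-6-(3-methylbut-2-en-1-yl)-2-oxo-2H-chromen-7-yl (5R,6R)-6-[(1S)-1-(tert-butyldimethylsilyloxy)ethyl]-5-methylcyclohex-1-ene-1-carboxylate | COc1c(CC=C(C)C)c(OC(=O)C3=CCC[C@@H](C)[C@H]3[C@H](C)O[Si](C)(C)C(C)(C)C)c(Br)c2oc(=O)c(C)c(C)c12
F5 | step 12 | 8-{(5R,6R)-6-[(1S)-1-(tert-butyldimethylsilyloxy)ethyl]-5-methylcyclohex-1-ene-1-carbonyl}-7-hydroxy-5-methoxy-3,4-dimethyl-6-(3-methylbut-2-en-1-yl)-2H-chromen-2-one | COc1c(CC=C(C)C)c(O)c(C(=O)C3=CCC[C@@H](C)[C@H]3[C@H](C)O[Si](C)(C)C(C)(C)C)c2oc(=O)c(C)c(C)c12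
F6 | step 9 | (2E,4E)-hexa-2,4-dienoyl azide | C/C=C/C=C/C(=O)N=[N+]=[N-]
F7 | step 9 | (1E,3E)-1-isocyanatopenta-1,3-diene | C/C=C/C=C/N=C=O
F8 | step 9 | tert-butyl (1E,3E)-penta-1,3-dien-1-ylcarbamate | C/C=C/C=C/NC(=O)OC(C)(C)C
F9 | step 9 | tert-butyl [(3S,3aR,4R,7S,7aR)-3,4-dimethyl-1-oxo-1,3,3a,4,7,7a-hexahydro-2-benzofuran-7-yl]carbamate | O=C1[C@H]2[C@@H](NC(=O)OC(C)(C)C)C=C[C@@H](C)[C@H]2[C@H](C)O1
F10 | step 9 | tert-butyl [(3S,3aR,4R,7S,7aR)-3,4-dimethyl-1-oxooctahydro-2-benzofuran-7-yl]carbamate | O=C1[C@H]2[C@@H](NC(=O)OC(C)(C)C)CC[C@@H](C)[C@H]2[C@H](C)O1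
F11 | step 6 | 5-methoxy-3,4-dimethyl-2-oxo-2H-chromen-7-yl 2,2-dimethylpropanoate | COc1cc(OC(=O)C(C)(C)C)cc2oc(=O)c(C)c(C)c12
F12 | step 6 | 7-hydroxy-5-methoxy-3,4-dimethyl-2H-chromen-2-one | COc1cc(O)cc2oc(=O)c(C)c(C)c12
F13 | step 6 | 8-bromo-7-hydroxy-5-methoxy-3,4-dimethyl-2H-chromen-2-one | COc1cc(O)c(Br)c2oc(=O)c(C)c(C)c12
F14 | step 6 | tert-butyl 2-methylbut-3-en-2-yl carbonate | C=CC(C)(C)OC(=O)OC(C)(C)C
F15 | step 6 | 8-bromo-5-methoxy-3,4-dimethyl-7-[(2-methylbut-3-en-2-yl)oxy]-2H-chromen-2-one | COc1cc(OC(C)(C)C=C)c(Br)c2oc(=O)c(C)c(C)c12
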